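Count the target that is left, not the target that was made, and these two vessels can be compared by hand.

| setting | theta | alpha |
|---|---|---|
| substrate | 0.12 M | 0.12 M |
| time | 6.0 min |  |
| remark | everything together in a closed stirred flask, run for 6.0 min | one stirred flow tank at steady state, fed with the mixture as stated, mean residence time 6.0 min |

    target → over-reaction product (k1 = 0.0035 /s)
    substrate → target (k2 = 4.0 × 10⁻⁶ /s)
    substrate + 2 target → 3 target (k3 = 1.2 /M²/s)
    substrate → decomposition product (k4 = 7.0 × 10⁻⁶ /s)

- the set-up with the highest share of target in all that became target or over-reaction product, at the outlet or at the end ("none" if the first two lie within 2 percentage points) (theta / alpha / none)
- share of target in all that became target or over-reaction product, at the outlet or at the end, theta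
- share of target in all that became target or over-reaction product, at the outlet or at the end, alpha

- for a step with 2 of a species take k times the square, and two of it per event
- the stated concentrations are those of everything mixed, before any reaction; amounts are the same in each set-up
- run time (theta): 6.0 min

I began by treating the feed of target as steady. My objection was that [substrate] falls, so I computed the fall: its two first-order losses took about 0.396% of it in 6.0 min, and the feed held near 2.88 × 10⁻⁵ M/min. I then carried one number, 1.26, the loss number: the constant of over-reaction times the time in the vessel, a Damköhler number. In theta, target made at an even rate and decaying for the time remaining keeps on average one minus e to the minus the loss number, divided by the loss number, which gave 56.9%. In alpha, the fraction left at steady state is one over one plus the loss number, which gave 44.2%. So I chose theta.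

My second objection was the autocatalytic step, whose gain k[substrate][target]² matches the over-reaction loss at [target] = 0.0243 M. The feed over the run in theta supplied 1.73 × 10⁻⁴ M, far less than that, so by this estimate the gain came to about 0.711% of the loss at that level of target, and I dropped the step.

The forecast also named theta, giving 57.1% (56.5% to 57.8%) for theta and 44.2% (44% to 44.5%) for alpha, and spoke of “a slow, nearly constant feed of target followed by first-order loss”. Its theta figure stood slightly above mine.

The simulation gave 56.8% for theta and 44.2% for alpha, so theta led by 13 percentage points. Target's half-life by over-reaction is 3.3 min, shorter than the 6.0 min spent in either vessel and far shorter than the 48 h of substrate by the step that makes target. At ten times the time, the loss number for theta becomes 12.6, and the same average gives 7.94%, against a simulated 7.81% at 60.0 min.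

Its constants come from no measurement; the rest is arithmetic.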